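Retrosynthesis: the C9 and C14 ketones come from ozonolysis of a 2,6,6-trimethylcyclohexene (C9=C14). The C1 ester comes from a silylated primary alcohol. The 1,2-dioxane is cut at O–C6, with C5–H traced back to C5–Hg.
Enabling feature: C6 is the fully substituted dioxane carbon, bearing methyl, the ring CH2 (C5) and the chain CH2 (C7). It can be read as the disubstituted end of an (E)-C5=C6 alkene homoallylic to a C3 hydroperoxide, so its configuration is stored as alkene geometry.
Further cuts: C3–OO (sulfonate displacement), C4–C5 (alkenyl metal plus terminal epoxide) and C6–CH3 (carboalumination of a terminal alkyne).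
Forward: the C1–C4 epoxide and the C5–C15 alkyne are joined and the peroxide is placed on C3. The only new ring, the dioxane, is then closed with mercury, and the cyclohexene is opened last.
Stereochemistry: C2 comes from the chiral pool. C3 comes from a catalyst-controlled kinetic resolution followed by SN2 inversion. C6 comes from syn carboalumination, anti peroxymercuration and a chair closure with the C3 side chain equatorial.

Key step: step 12

Remark: labels C1–C15 follow the target (C1 ester carbon, C3–C6 dioxane carbons, C7–C15 side chain). In step 17 the carbonyl oxide is assumed to form at C14; the C9 alternative would be reduced to the same diketone.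

Step 1
Reactants: 1 methyl (S)-3-hydroxy-2-methylpropanoate
Product: 2 methyl (S)-3-[(tert-butyldimethylsilyl)oxy]-2-methylpropanoate
Conditions: TBSCl, imidazole, CH2Cl2, 0 °C to rt
Reagents that add atoms: tert-butyldimethylsilyl chloride, CC(C)(C)[Si](C)(C)Cl
Why: Imidazole-promoted silylation of a primary alcohol masks the future C1 oxygen and leaves the C2 stereocentre untouched.

Step 2
Reactants: 2 methyl (S)-3-[(tert-butyldimethylsilyl)oxy]-2-methylpropanoate
Product: 3 (S)-3-[(tert-butyldimethylsilyl)oxy]-2-methylpropanal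
Conditions: i-Bu2AlH (1.05 equiv), CH2Cl2, −78 °C; aq. potassium sodium tartrate
Reagents that add atoms: none
Why: Partial ester reduction with i-Bu2AlH stops at the aluminium hemiacetal at −78 °C, which collapses to the aldehyde only on work-up, so over-reduction and C2 epimerisation should stay small.

Step 3
Reactants: 3 (S)-3-[(tert-butyldimethylsilyl)oxy]-2-methylpropanal
Product: 4 (R)-tert-butyldimethyl[(2-methylbut-3-en-1-yl)oxy]silane
Conditions: Ph3PCH3Br, n-BuLi, THF, 0 °C; then 3, −78 °C to rt
Reagents that add atoms: methyltriphenylphosphonium bromide, C[P+](c1ccccc1)(c1ccccc1)c1ccccc1.[Br-]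
Why: Wittig methylenation with the non-stabilised ylide is fast at low temperature, so the α-stereocentre passes into the alkene unchanged (the descriptor changes only through priorities).

Step 4
Reactants: 4 (R)-tert-butyldimethyl[(2-methylbut-3-en-1-yl)oxy]silane
Product: 5 2-[(S)-1-[(tert-butyldimethylsilyl)oxy]propan-2-yl]oxirane as a mixture of C3 epimers
Conditions: mCPBA, CH2Cl2, 0 °C to rt
Reagents that add atoms: 3-chloroperoxybenzoic acid, OOC(=O)c1cccc(Cl)c1
Why: Prilezhaev epoxidation of a monosubstituted alkene is reliable but little substrate control is expected, so both C3 epimers are accepted here and sorted in the next step.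

Step 5
Reactants: 5 2-[(S)-1-[(tert-butyldimethylsilyl)oxy]propan-2-yl]oxirane (C3 epimers)
Product: 6 (S)-2-[(S)-1-[(tert-butyldimethylsilyl)oxy]propan-2-yl]oxirane
Conditions: (S,S)-(salen)Co(OAc) (0.5 mol %; salen = N,N'-bis(3,5-di-tert-butylsalicylidene)cyclohexane-1,2-diaminate), H2O (slight excess over the 3R epimer), THF, 0 °C to rt
Reagents that add atoms: none
Why: In the Jacobsen hydrolytic kinetic resolution the trivalent cobalt (S,S)-salen complex hydrolyses the (3R)-epoxide much faster than the (3S)-epoxide irrespective of C2, so the catalyst sets C3 and the polar diol is removed by chromatography.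

Step 6
Reactants: 7 dihydro-β-ionone, 4-(2,6,6-trimethylcyclohex-1-en-1-yl)butan-2-one
Product: 9 2-(but-3-yn-1-yl)-1,3,3-trimethylcyclohex-1-ene, via enol phosphate 8 (not isolated)
Conditions: LiN(i-Pr)2 (1.05 equiv), THF, −78 °C; ClP(O)(OEt)2, −78 °C to rt; added to LiN(i-Pr)2 (2.3 equiv), THF, −78 °C to rt; H2O
Reagents that add atoms: none
Why: The Negishi conversion of a methyl ketone into a terminal alkyne proceeds by kinetic deprotonation at the methyl group, O-phosphorylation and base-induced elimination of diethyl phosphate, with the hindered ring alkene as a spectator.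

Step 7
Reactants: 9 2-(but-3-yn-1-yl)-1,3,3-trimethylcyclohex-1-ene; 6 (S)-2-[(S)-1-[(tert-butyldimethylsilyl)oxy]propan-2-yl]oxirane
Product: 12 (2S,3R,5E)-1-[(tert-butyldimethylsilyl)oxy]-2,6-dimethyl-8-(2,6,6-trimethylcyclohex-1-en-1-yl)oct-5-en-3-ol, via alkenylalane 10 (not isolated), via lithium alanate 11 (not isolated)
Conditions: 9 (1.5 equiv), AlMe3 (2 equiv), Cp2ZrCl2 (0.2 equiv), CH2Cl2, rt; volatiles removed, hexane; n-BuLi, 0 °C; 6, THF, 0 °C to rt; aq. potassium sodium tartrate
Reagents that add atoms: trimethylaluminium, C[Al](C)C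
Why: Negishi zirconium-catalysed carboalumination adds methyl and aluminium syn with aluminium at the terminus, which fixes the (E)-C5=C6 geometry, and the more nucleophilic butyl alanate then opens the terminal epoxide at its CH2 carbon (C4) with retention of alkene geometry and without touching C3.

Step 8
Reactants: 12 (2S,3R,5E)-1-[(tert-butyldimethylsilyl)oxy]-2,6-dimethyl-8-(2,6,6-trimethylcyclohex-1-en-1-yl)oct-5-en-3-ol
Product: 13 (2S,3R,5E)-1-[(tert-butyldimethylsilyl)oxy]-2,6-dimethyl-8-(2,6,6-trimethylcyclohex-1-en-1-yl)oct-5-en-3-yl methanesulfonate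
Conditions: MsCl, Et3N, CH2Cl2, 0 °C
Reagents that add atoms: methanesulfonyl chloride, CS(=O)(=O)Cl
Why: Sulfonylation of a secondary alcohol takes place at oxygen and therefore retains the C3 configuration.

Step 9
Reactants: 14 2,3-dimethylbut-2-ene
Product: 15 2-methoxypropan-2-yl hydroperoxide
Conditions: O3, MeOH/CH2Cl2, −78 °C; concentrated cold and used as a solution
Reagents that add atoms: ozone, [O-][O+]=O; methanol, CO
Why: In a Criegee ozonolysis run in a participating solvent, acetone O-oxide is captured by methanol to give a hydroperoxy ketal, a hydrogen peroxide equivalent blocked at one oxygen.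

Step 10
Reactants: 13 (2S,3R,5E)-methanesulfonate; 15 2-methoxypropan-2-yl hydroperoxide
Product: 16 (2S,3S,5E)-1-[(tert-butyldimethylsilyl)oxy]-2,6-dimethyl-8-(2,6,6-trimethylcyclohex-1-en-1-yl)oct-5-en-3-yl 2-methoxypropan-2-yl peroxide
Conditions: 15 (2 equiv), CsOH·H2O, DMF, 0 °C to rt
Reagents that add atoms: none
Why: In this SN2 alkylation of a cesium alkylperoxide by a secondary sulfonate in a dipolar aprotic solvent, the weakly basic α-effect nucleophile attacks C3 from the rear and inverts it to the configuration of the target, while the ketal blocks a second alkylation.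

Step 11
Reactants: 16 (2S,3S,5E)-peroxyketal
Product: 17 (2S,3S,5E)-1-[(tert-butyldimethylsilyl)oxy]-2,6-dimethyl-8-(2,6,6-trimethylcyclohex-1-en-1-yl)oct-5-en-3-yl hydroperoxide
Conditions: AcOH/THF/H2O, 0 °C to rt, short contact
Reagents that add atoms: none
Why: Mild acid hydrolysis of an acyclic mixed peroxyketal ionises through the methoxy-stabilised carbenium ion far faster than a primary tert-butyldimethylsilyl ether is cleaved, and it does not involve the C3–O bond.

Step 12
Reactants: 17 (2S,3S,5E)-alkenyl hydroperoxide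
Product: 19 bromo{(3R,4S,6S)-6-[(2S)-1-[(tert-butyldimethylsilyl)oxy]propan-2-yl]-3-methyl-3-[2-(2,6,6-trimethylcyclohex-1-en-1-yl)ethyl]-1,2-dioxan-4-yl}mercury (2S,3S,5S,6R in target numbering), via acetoxymercurial 18 (not isolated)
Conditions: Hg(OAc)2 (1.05 equiv), CH2Cl2, 0 °C to rt; then aq. KBr
Reagents that add atoms: mercury diacetate, CC(=O)O[Hg]OC(C)=O; potassium bromide, [K+].[Br-]
Why: Divalent mercury binds the accessible C5=C6 π bond reversibly as a mercurinium ion, and the terminal oxygen of the C3 hydroperoxide opens it at tertiary C6 from the face opposite the metal with loss of AcOH; this is cycloperoxymercuration of an unsaturated hydroperoxide, a known entry to 1,2-dioxanes. The single ring formed (O1, O2, C3–C6) closes 6-endo-trig, because the cationic character at the tertiary terminus outweighs 5-exo attack at secondary C5, which would give a 1,2-dioxolane. C5 and C6 are fixed relative to each other by anti addition to the (E)-alkene: in the chair the C–Hg bond is antiperiplanar to the forming ring bond O–C6 and hence equatorial, which places C7 equatorial and the C6 methyl axial. Both centres are fixed relative to C3 by the preference of the branched C2 side chain for the equatorial site of that chair, so the C6 methyl and the C3 side chain should end up cis, as the target requires. The step also needs chemoselectivity over the C9=C14 ring alkene, which is tetrasubstituted, flanked by the gem-dimethyl carbon and has no internal nucleophile, so its mercuration should be slow and reversible. Exchange of acetate for bromide with KBr gives the less polar, more easily handled organomercurial 19.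

Step 13
Reactants: 19 5-bromomercurio-1,2-dioxane
Product: 20 tert-butyldimethyl{(2S)-2-[(3S,6R)-6-methyl-6-[2-(2,6,6-trimethylcyclohex-1-en-1-yl)ethyl]-1,2-dioxan-3-yl]propoxy}silane
Conditions: NaBH4, 2 M aq. NaOH, CH2Cl2, 0 °C
Reagents that add atoms: none
Why: Hydride demercuration, a radical chain through the alkylmercury hydride, replaces mercury at C5 by hydrogen and erases that auxiliary stereocentre, and the ring should hold the C5 radical orbital away from the O–O axis and the C6–O bond, so epoxide formation and peroxyl loss are slower than for acyclic β-peroxy radicals.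

Step 14
Reactants: 20 silyl-protected 1,2-dioxane
Product: 21 (2S)-2-[(3S,6R)-6-methyl-6-[2-(2,6,6-trimethylcyclohex-1-en-1-yl)ethyl]-1,2-dioxan-3-yl]propan-1-ol
Conditions: HF·pyridine, pyridine, THF, 0 °C to rt
Reagents that add atoms: none
Why: Fluoride desilylation in a buffered, weakly acidic medium is chosen because basic fluoride could abstract the C3 hydrogen and start Kornblum–DeLaMare cleavage of the peroxide.

Step 15
Reactants: 21 dioxanyl propanol
Product: 23 (2R)-2-[(3S,6R)-6-methyl-6-[2-(2,6,6-trimethylcyclohex-1-en-1-yl)ethyl]-1,2-dioxan-3-yl]propanoic acid, via aldehyde 22 (not isolated)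
Conditions: TEMPO (0.2 equiv), PhI(OAc)2 (2.2 equiv), MeCN/H2O (1:1), rt
Reagents that add atoms: water, O
Why: Oxoammonium (TEMPO) oxidation with PhI(OAc)2 as terminal oxidant takes the primary alcohol through the aldehyde hydrate to the acid in a near-neutral medium, which spares the O–O bond, the tetrasubstituted alkene and the epimerisable C2 centre.

Step 16
Reactants: 23 dioxanyl propanoic acid
Product: 24 methyl (2R)-2-[(3S,6R)-6-methyl-6-[2-(2,6,6-trimethylcyclohex-1-en-1-yl)ethyl]-1,2-dioxan-3-yl]propanoate
Conditions: TMSCHN2, toluene/MeOH, 0 °C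
Reagents that add atoms: (trimethylsilyl)diazomethane, C[Si](C)(C)C=[N+]=[N-]
Why: Esterification of a carboxylic acid with a diazoalkane needs no base and so avoids β-elimination of the peroxide and epimerisation at C2.

Step 17
Reactants: 24 cyclohexenyl methyl ester
Product: 26 diacarperoxide C, via methoxy hydroperoxide 25 (not isolated)
Conditions: O3, CH2Cl2/MeOH, −78 °C; then Me2S, −78 °C to rt
Reagents that add atoms: ozone, [O-][O+]=O
Why: Criegee ozonolysis of the electron-rich tetrasubstituted ring alkene in the presence of methanol, followed by sulfide reduction that consumes hydroperoxides but not dialkyl peroxides, unveils the C9 and C14 ketones with all three stereocentres untouched (C6 becomes S only through a priority change).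

Compound list
1 | methyl (S)-3-hydroxy-2-methylpropanoate | COC(=O)[C@@H](C)CO | starting material
2 | methyl (S)-3-[(tert-butyldimethylsilyl)oxy]-2-methylpropanoate | COC(=O)[C@@H](C)CO[Si](C)(C)C(C)(C)C | intermediate
3 | (S)-3-[(tert-butyldimethylsilyl)oxy]-2-methylpropanal | O=C[C@@H](C)CO[Si](C)(C)C(C)(C)C | intermediate
4 | (R)-tert-butyldimethyl[(2-methylbut-3-en-1-yl)oxy]silane | C=C[C@@H](C)CO[Si](C)(C)C(C)(C)C | intermediate
5 | 2-[(S)-1-[(tert-butyldimethylsilyl)oxy]propan-2-yl]oxirane, C3 epimers | CC(C)(C)[Si](C)(C)OC[C@H](C)C1CO1 | intermediate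
6 | (S)-2-[(S)-1-[(tert-butyldimethylsilyl)oxy]propan-2-yl]oxirane | CC(C)(C)[Si](C)(C)OC[C@H](C)[C@H]1CO1 | intermediate
7 | dihydro-β-ionone | CC(=O)CCC1=C(C)CCCC1(C)C | starting material
8 | diethyl 4-(2,6,6-trimethylcyclohex-1-en-1-yl)but-1-en-2-yl phosphate | C=C(CCC1=C(C)CCCC1(C)C)OP(=O)(OCC)OCC | intermediate
9 | 2-(but-3-yn-1-yl)-1,3,3-trimethylcyclohex-1-ene | C#CCCC1=C(C)CCCC1(C)C | intermediate
10 | (E)-dimethyl[2-methyl-4-(2,6,6-trimethylcyclohex-1-en-1-yl)but-1-en-1-yl]alane | C[Al](C)/C=C(\C)CCC1=C(C)CCCC1(C)C | intermediate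
11 | lithium butyldimethyl[(E)-2-methyl-4-(2,6,6-trimethylcyclohex-1-en-1-yl)but-1-en-1-yl]alanate | [Li+].CCCC[Al-](C)(C)/C=C(\C)CCC1=C(C)CCCC1(C)C | intermediate
12 | (2S,3R,5E)-1-[(tert-butyldimethylsilyl)oxy]-2,6-dimethyl-8-(2,6,6-trimethylcyclohex-1-en-1-yl)oct-5-en-3-ol | CC(C)(C)[Si](C)(C)OC[C@H](C)[C@H](O)C/C=C(\C)CCC1=C(C)CCCC1(C)C | intermediate
13 | methanesulfonate of 12 (2S,3R,5E) | CC(C)(C)[Si](C)(C)OC[C@H](C)[C@H](OS(C)(=O)=O)C/C=C(\C)CCC1=C(C)CCCC1(C)C | intermediate
14 | 2,3-dimethylbut-2-ene | CC(C)=C(C)C | starting material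
15 | 2-methoxypropan-2-yl hydroperoxide | COC(C)(C)OO | intermediate
16 | (2S,3S,5E)-C3 2-methoxypropan-2-yl peroxide | CC(C)(C)[Si](C)(C)OC[C@H](C)[C@@H](OOC(C)(C)OC)C/C=C(\C)CCC1=C(C)CCCC1(C)C | intermediate
17 | (2S,3S,5E)-C3 hydroperoxide, precursor of the key step | CC(C)(C)[Si](C)(C)OC[C@H](C)[C@@H](OO)C/C=C(\C)CCC1=C(C)CCCC1(C)C | intermediate
18 | 5-acetoxymercurio-1,2-dioxane (2S,3S,5S,6R) | CC(C)(C)[Si](C)(C)OC[C@H](C)[C@@H]1C[C@H]([Hg]OC(C)=O)[C@@](C)(CCC2=C(C)CCCC2(C)C)OO1 | intermediate
19 | 5-bromomercurio-1,2-dioxane (2S,3S,5S,6R), product of the key step | CC(C)(C)[Si](C)(C)OC[C@H](C)[C@@H]1C[C@H]([Hg]Br)[C@@](C)(CCC2=C(C)CCCC2(C)C)OO1 | intermediate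
20 | demercurated silyl ether (2S,3S,6R) | CC(C)(C)[Si](C)(C)OC[C@H](C)[C@@H]1CC[C@@](C)(CCC2=C(C)CCCC2(C)C)OO1 | intermediate
21 | dioxanyl propan-1-ol (2S,3S,6R) | OC[C@H](C)[C@@H]1CC[C@@](C)(CCC2=C(C)CCCC2(C)C)OO1 | intermediate
22 | dioxanyl propanal (2R,3S,6R) | O=C[C@H](C)[C@@H]1CC[C@@](C)(CCC2=C(C)CCCC2(C)C)OO1 | intermediate
23 | dioxanyl propanoic acid (2R,3S,6R) | OC(=O)[C@H](C)[C@@H]1CC[C@@](C)(CCC2=C(C)CCCC2(C)C)OO1 | intermediate
24 | methyl ester of 23 (2R,3S,6R) | COC(=O)[C@H](C)[C@@H]1CC[C@@](C)(CCC2=C(C)CCCC2(C)C)OO1 | intermediate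
25 | C9 ketone, C14 methoxy hydroperoxide (C14 unassigned) | COC(=O)[C@H](C)[C@@H]1CC[C@@](C)(CCC(=O)C(C)(C)CCCC(C)(OC)OO)OO1 | intermediate
26 | diacarperoxide C, methyl (2R)-2-[(3S,6S)-6-(4,4-dimethyl-3,8-dioxononyl)-6-methyl-1,2-dioxan-3-yl]propanoate | COC(=O)[C@H](C)[C@@H]1CC[C@@](C)(CCC(=O)C(C)(C)CCCC(C)=O)OO1 | target

Total step count: 17.
Longest linear sequence: 15 (steps 1–5, 7, 8, 10–17).

Steps most likely to fail

**Step 10.** Three processes could outrun clean inversion at the β-branched C3:
- E2 loss of the sulfonate towards the conjugated diene;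
- attack of the peroxide anion at sulfur;
- ionisation assisted by the C5=C6 π bond.

The fallback reaches the same peroxyketal by double inversion through a halide, the electrophile class best suited to cesium peroxide alkylation. It sets out from 5 and comes back at 16. Resolution of 5 with the enantiomeric (R,R)-(salen)Co(OAc) keeps the (3R)-epoxide F1. Alanate 11 opens it, as in step 7, to the 2,3-syn alcohol F2. An Appel reaction (CBr4, PPh3, CH2Cl2) converts this with inversion into the (3R)-bromide F3. CsOH·H2O and 15 in DMF then displace bromide with a second inversion to give 16.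

**Step 12.** Three processes could erode the key closure:
- poor facial selectivity of the chair closure (side chain axial instead of equatorial);
- competing 5-exo closure;
- mercuration of the ring alkene.

The fallback forms the same O–C6 bond and the same ring, but the face is chosen by a reagent. It sets out from 16 and comes back at 20. Shi epoxidation uses the L-fructose-derived ketone (KHSO5, K2CO3, MeCN/dimethoxymethane/H2O, 0 °C). Its bulky dioxirane should prefer the trisubstituted alkene and give the (5S,6S)-epoxy peroxyketal F4. Aqueous AcOH frees the epoxy hydroperoxide F5. Catalytic camphorsulfonic acid in CH2Cl2 then lets the terminal peroxide oxygen open the epoxide at tertiary C6 with inversion (6-endo), giving the 5-hydroxy-1,2-dioxane F6. 1,1'-Thiocarbonyldiimidazole converts it into the imidazolylthiocarbonate F7. Barton–McCombie deoxygenation (Bu3SnH, Et3B, air, rt) gives 20.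

**Step 13.** The C5 radical could attack the O–O bond or expel the peroxyl radical before it abstracts hydrogen, and the aqueous base could start cleavage of the peroxide at C3–H. The fallback avoids any substituent at C5 and closes the ring at the other end. It sets out from 13 and comes back at 20. Mukaiyama–Isayama peroxidation uses Co(thd)2 (thd = 2,2,6,6-tetramethylheptane-3,5-dionate), O2 and Et3SiH in 1,2-dichloroethane at rt. It is expected to hydroperoxysilylate only the trisubstituted alkene at C6, giving the triethylsilylperoxy mesylate F8 as both C6 epimers. One equivalent of n-Bu4NF in THF at 0 °C frees the peroxide anion, which displaces the C3 mesylate intramolecularly with inversion. This gives 20 together with its 6-epimer F9, to be separated by chromatography. Control at C6 is the price paid.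

Further compounds
F1 | step 10 | (R)-2-[(S)-1-[(tert-butyldimethylsilyl)oxy]propan-2-yl]oxirane | CC(C)(C)[Si](C)(C)OC[C@H](C)[C@@H]1CO1
F2 | step 10 | (2S,3S,5E)-1-[(tert-butyldimethylsilyl)oxy]-2,6-dimethyl-8-(2,6,6-trimethylcyclohex-1-en-1-yl)oct-5-en-3-ol | CC(C)(C)[Si](C)(C)OC[C@H](C)[C@@H](O)C/C=C(\C)CCC1=C(C)CCCC1(C)C
F3 | step 10 | (2S,3R,5E)-3-bromo-1-[(tert-butyldimethylsilyl)oxy]-2,6-dimethyl-8-(2,6,6-trimethylcyclohex-1-en-1-yl)oct-5-ene | CC(C)(C)[Si](C)(C)OC[C@H](C)[C@H](Br)C/C=C(\C)CCC1=C(C)CCCC1(C)C
F4 | step 12 | (2S,3S,5S,6S)-5,6-epoxide of peroxyketal 16 | CC(C)(C)[Si](C)(C)OC[C@H](C)[C@@H](OOC(C)(C)OC)C[C@@H]1O[C@@]1(C)CCC2=C(C)CCCC2(C)C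
F5 | step 12 | (2S,3S,5S,6S)-5,6-epoxy C3 hydroperoxide | CC(C)(C)[Si](C)(C)OC[C@H](C)[C@@H](OO)C[C@@H]1O[C@@]1(C)CCC2=C(C)CCCC2(C)C
F6 | step 12 | (2S,3S,5S,6R)-5-hydroxy derivative of 20 | CC(C)(C)[Si](C)(C)OC[C@H](C)[C@@H]1C[C@H](O)[C@@](C)(CCC2=C(C)CCCC2(C)C)OO1
F7 | step 12 | O-(imidazol-1-ylthiocarbonyl) derivative of F6 | CC(C)(C)[Si](C)(C)OC[C@H](C)[C@@H]1C[C@H](OC(=S)n2ccnc2)[C@@](C)(CCC3=C(C)CCCC3(C)C)OO1
F8 | step 13 | (2S,3R)-3-mesyloxy-6-(triethylsilylperoxy) compound, C6 epimers | CC(C)(C)[Si](C)(C)OC[C@H](C)[C@H](OS(C)(=O)=O)CCC(C)(OO[Si](CC)(CC)CC)CCC1=C(C)CCCC1(C)C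
F9 | step 13 | 6-epimer of 20 (2S,3S,6S) | CC(C)(C)[Si](C)(C)OC[C@H](C)[C@@H]1CC[C@](C)(CCC2=C(C)CCCC2(C)C)OO1
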